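One ratio carries these flasks: the rate at which starting material goes to intermediate over the total rate at which it is consumed.

    starting material → side product (k1 = 0.13 h⁻¹)
    starting material → intermediate (k2 = 0.13 h⁻¹)
    intermediate → target (k3 = 0.058 h⁻¹)
    starting material + protic impurity → quenched substrate (k4 = 1.4 M⁻¹ h⁻¹)

| setting | spring | dusk | noon | winter |
|---|---|---|---|---|
| starting material | 20 mM | 20 mM | 20 mM | 20 mM (fed, over 20.0 h) |
| protic impurity | 10.0 mM | 10.0 mM | 10.0 mM | 10.0 mM |
| time | 20 h |  |  | 20 h |
| remark | a closed flask charged with all of it at once and left for 20 h | a single well-mixed tank run continuously and read at steady state, 20 h in it on average | a single well-mixed tank run continuously and read at steady state, 100 h in it on average | all but starting material at the start; starting material goes in evenly over 20.0 h, the run ends at 20 h |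

* the set-up with the highest amount of target at the outlet or at the end, in percent of the starting material put in ("none" if the first two lie within 2 percentage points) (spring / dusk / noon / winter / none)
* amount of target at the outlet or at the end, in percent of the starting material put in, spring
* amount of target at the outlet or at the end, in percent of the starting material put in, dusk
* amount of target at the outlet or at the end, in percent of the starting material put in, noon
* amount of target at the outlet or at the end, in percent of the starting material put in, winter

Here is the chain by hand, with H the protic impurity concentration, k the rate constant of intermediate → target, τ the mean residence time, and Y the target as a share of the starting material put in.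

1. Quenching is second order, but with H held at 10.0 mM it is pseudo-first-order with constant 0.0140 h⁻¹, which is smaller than 0.13 h⁻¹.

2. Starting material then decays with K = 0.274 h⁻¹, the sum of its three first-order constants. Its lifetime of 3.65 h is shorter than the 17.2 h of intermediate, so intermediate → target is the rate-limiting step.

3. The branching share f, the rate constant to intermediate divided by K, is 47.4 %. With H constant, it is the estimated yield of target once both steps are complete.

4. For two first-order steps in a closed flask, Y(t) = f[1 − (K e^(−kt) − k e^(−Kt))/(K − k)]. Spring gives 28.6 %.

5. In a tank, Y = f · Kτ/(1 + Kτ) · kτ/(1 + kτ). Dusk gives 21.5 % and noon 39.0 %.

6. In winter, material enters on average at mid-dosing, so as an estimate Y(t) is read at 10.0 h, which gives 14.6 %. You commit to noon as the highest.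

7. The weak link is the constant H. Quenching takes about 1.02 mM of impurity, so H ends near 8.98 mM. Reforged with that end value, K is 0.273 h⁻¹ and f is 47.7 %. That shift of 0.30 percentage points is smaller than the 7 points between dusk and winter, the closest pair of hand values, so the hand ranking stands.

The forecast names noon, with 28.7 % for spring, 21.6 % for dusk, 39.2 % for noon and 14.2 % for winter, holding that “a little under half of it goes to intermediate”. The two part most on winter, where the hand value stands 0.40 points higher.

The simulation gives noon, with 28.7 % for spring, 21.6 % for dusk, 39.2 % for noon and 14.2 % for winter.

So spring has reached 0.605 of f at 20 h. Left standing until 48.0 h, the same Y(t) gives 43.7 %. That neighbouring flask reads 43.8 % of target, with 3.73 % still standing as intermediate. Spring at 200 h reads 47.6 %, against f of 47.4 %.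

The constants stand for no real mixture; no experiment stands behind them.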